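The pyridine ring is derived from a pyrrole by insertion of one carbon. In the target, pyridine C3, which bears the acyl group, is flanked by the unsubstituted ring carbons C2 and C4, so it can be delivered as a carboxylated carbenoid into the C4=C5 bond of 3-decyl-1H-pyrrole, whose C3 chain ends up at pyridine C5. One operation (cyclopropanation, then ring opening with loss of HBr) forms the C2–C3 and C3–C4 bonds, enlarges the five-membered ring to the six-membered ring and installs the ester. The precursor is the N-unprotected 3-decylpyrrole, released from its N-silyl storage form just before use. The ester is then converted into the nonyl ketone.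

Key step: step 4

Assumption: the target has no stereocentre and no stereogenic double bond, so it is a single achiral compound and no enantiocontrol is needed.

Step 1
Reactants: 1 3-bromo-1-(triisopropylsilyl)-1H-pyrrole; 2 1-iododecane
Product: 4 3-decyl-1-(triisopropylsilyl)-1H-pyrrole, via 3-lithio-1-(triisopropylsilyl)pyrrole 3 (not isolated)
Conditions: t-BuLi (2.0 equiv), THF, −78 °C; then 2 (1.2 equiv), −78 °C → rt
Reagents that add atoms: none
Why: Bromine–lithium exchange with t-BuLi is fast at −78 °C (the second equivalent destroys the t-BuBr formed), the bulky N-silyl group keeps the lithium at C3, and the 3-lithiopyrrole is alkylated by the primary iodide in an SN2 reaction (halogen–metal exchange followed by alkylation).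

Step 2
Reactants: 4 3-decyl-1-(triisopropylsilyl)-1H-pyrrole
Product: 5 3-decyl-1H-pyrrole
Conditions: TBAF (1.1 equiv, 1 M in THF), THF, 0 °C → rt; aqueous work-up; kept cold under argon and used promptly
Reagents that add atoms: none
Why: Fluoride attacks silicon and the strong Si–F bond drives N–Si cleavage (fluoride desilylation), the pyrrolide being protonated by water, and these non-acidic conditions avoid the oligomerisation to which electron-rich 3-alkylpyrroles are prone.

Step 3
Reactants: 6 ethyl diazoacetate
Product: 7 ethyl bromodiazoacetate (ethyl 2-bromo-2-diazoacetate)
Conditions: NBS (1.1 equiv), DBU (1.3 equiv), CH2Cl2, 0 °C, 5–10 min; rapid cold filtration through a short silica pad; kept at ≤0 °C as a CH2Cl2 solution, not concentrated, used at once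
Reagents that add atoms: N-bromosuccinimide, O=C1CCC(=O)N1Br
Why: The diazo C–H is acidic enough for DBU-assisted electrophilic bromination by NBS with retention of the diazo group (electrophilic halogenation of a diazoacetate); the product is thermally labile, so it is handled only cold and in solution.

Step 4
Reactants: 5 3-decyl-1H-pyrrole; 7 ethyl bromodiazoacetate
Product: 9 ethyl 5-decylnicotinate (ethyl 5-decylpyridine-3-carboxylate), via 6-bromo-2-azabicyclo[3.1.0]hex-3-ene ester 8 (not isolated)
Conditions: Rh2(esp)2 (2 mol%), Cs2CO3 (2 equiv), CH2Cl2, 0 °C → rt; cold CH2Cl2 solution of 7 (1.5 equiv) added over ca. 30 min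
Reagents that add atoms: none
Why: Rh2(esp)2 decomposes 7 with loss of N2 to an electrophilic bromo(ethoxycarbonyl)carbenoid, which bonds to the unhindered α-carbon C5 of the electron-rich pyrrole and closes onto C4 to give bromocyclopropane 8. The nitrogen lone pair then drives a disrotatory 2π-electrocyclic opening of the cyclopropane with departure of bromide, cleaving the former C4–C5 bond to an N–H pyridinium that Cs2CO3 deprotonates, so that the inserted carbon becomes pyridine C3 with its ester already in place. The closest known reaction type is the Ciamician–Dennstedt ring expansion in its rhodium/halodiazoacetate form, which converts N–H indoles into quinoline-3-carboxylates, and insertion of halocarbenes into N–H pyrroles to give 3-substituted pyridines is likewise established. The three-membered ring closes by [2+1] carbenoid addition and the six-membered ring arises by ring expansion of the bicyclo[3.1.0] system and not by a cyclisation; the three stereocentres of 8 form as a racemate of no consequence because all of them become sp2 carbons in 9. The step needs site selectivity for C4=C5 over C2=C3 and for carbon over N–H insertion: the decyl chain at C3 and the bulky esp-ligated carbenoid shield C2 and its trisubstituted double bond, the N–H is left free because its lone pair and proton are required for opening and aromatisation, and the carbonate removes the HBr that would otherwise oligomerise the pyrrole. Attack at the wrong bond would give ethyl 4-decylnicotinate, which should be separable by chromatography and recognisable by the ortho coupling between H5 and H6.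

Step 5
Reactants: 9 ethyl 5-decylnicotinate; 10 ethyl decanoate
Product: 13 1-(5-decylpyridin-3-yl)decan-1-one, via ethyl decanoate lithium enolate 11 (not isolated), via β-keto ester ethyl 2-(5-decylpyridine-3-carbonyl)decanoate 12 (not isolated)
Conditions: 10 (2.2 equiv), LDA (2.1 equiv), THF, −78 °C, 30 min; 9 (1.0 equiv), −78 → 0 °C; then 6 M HCl/AcOH, 100 °C; aq. NaOH to pH 9, extraction
Reagents that add atoms: none
Why: In this crossed Claisen condensation the preformed ester enolate (no free amide base left to metalate the pyridine) acylates on the non-enolisable, electron-poor nicotinate ester and the β-keto ester is held as its enolate, after which hot aqueous acid hydrolyses the ester and the β-keto acid decarboxylates, erasing the racemic α-stereocentre of 12.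

Compound list
1 | 3-bromo-1-(triisopropylsilyl)-1H-pyrrole | CC(C)[Si](C(C)C)(C(C)C)n1ccc(Br)c1 | starting material
2 | 1-iododecane | CCCCCCCCCCI | starting material
3 | 3-lithio-1-(triisopropylsilyl)-1H-pyrrole (not isolated) | [Li]c1ccn([Si](C(C)C)(C(C)C)C(C)C)c1 | intermediate
4 | 3-decyl-1-(triisopropylsilyl)-1H-pyrrole | CCCCCCCCCCc1ccn([Si](C(C)C)(C(C)C)C(C)C)c1 | intermediate
5 | 3-decyl-1H-pyrrole | CCCCCCCCCCc1cc[nH]c1 | intermediate
6 | ethyl diazoacetate | CCOC(=O)C=[N+]=[N-] | starting material
7 | ethyl bromodiazoacetate (ethyl 2-bromo-2-diazoacetate; cold solution, used at once) | CCOC(=O)C(Br)=[N+]=[N-] | intermediate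
8 | ethyl 6-bromo-4-decyl-2-azabicyclo[3.1.0]hex-3-ene-6-carboxylate (not isolated; racemic, configuration at C6 not controlled) | CCOC(=O)C1(Br)C2NC=C(CCCCCCCCCC)C12 | intermediate
9 | ethyl 5-decylnicotinate (ethyl 5-decylpyridine-3-carboxylate) | CCCCCCCCCCc1cncc(C(=O)OCC)c1 | intermediate
10 | ethyl decanoate | CCCCCCCCCC(=O)OCC | starting material
11 | lithium enolate of ethyl decanoate (not isolated; enolate geometry without consequence) | CCCCCCCCC=C(OCC)O[Li] | intermediate
12 | ethyl 2-(5-decylpyridine-3-carbonyl)decanoate (not isolated; racemic) | CCCCCCCCC(C(=O)OCC)C(=O)c1cncc(CCCCCCCCCC)c1 | intermediate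
13 | 1-(5-decylpyridin-3-yl)decan-1-one (achiral) | CCCCCCCCCCc1cncc(C(=O)CCCCCCCCC)c1 | target

Total step count: 5
Longest linear sequence: 4 steps (steps 1, 2, 4 and 5, from compound 1); step 3 is a one-step branch that supplies 7 for the key step.

Steps most likely to fail

1. Step 4. The carbenoid may attack C2 next to the decyl chain or the N–H, may alkylate a ring carbon without closing the cyclopropane, or may be lost to dimerisation and to binding of the catalyst by the pyridine product, so that the ring expansion is unselective or inefficient. Fallback, setting out from 2 and returning at 9: zinc insertion into 1-iododecane 2 (Zn dust, LiCl, THF, 40 °C) should give decylzinc iodide F1, and Negishi coupling of this with commercially available ethyl 5-bromonicotinate (Pd(OAc)2/SPhos, THF, rt to 50 °C) should give 9 with the 3,5-pattern fixed by the bromide; the route then continues with step 5.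

2. Step 5. Self-condensation of the ester enolate may outrun the crossed acylation, or the nicotinate may be consumed by base-mediated side reactions at the pyridine ring, leaving the condensation incomplete. Fallback, setting out from 9 and returning at 13: aminolysis of 9 with N,O-dimethylhydroxylamine hydrochloride and i-PrMgCl (THF, −20 °C) should give the Weinreb amide 5-decyl-N-methoxy-N-methylnicotinamide F2, and addition of nonylmagnesium bromide (THF, 0 °C) should stop at the chelated tetrahedral intermediate and release 13 on aqueous work-up.

3. Step 1. The SN2 alkylation of the hindered 3-lithiopyrrole may be slow, so that protonation of the organolithium (net debromination) or elimination from the iodide competes. Fallback, setting out from 1 and returning at 4: hydroboration of 1-decene with 9-BBN (THF, rt) should give B-decyl-9-borabicyclo[3.3.1]nonane F3, which would be coupled with bromide 1 in a B-alkyl Suzuki–Miyaura reaction (PdCl2(dppf), K3PO4, THF/DMF/H2O, 60 °C) to give 4.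

Further compounds
F1 | step 4 | decylzinc iodide | CCCCCCCCCC[Zn]I
F2 | step 5 | 5-decyl-N-methoxy-N-methylnicotinamide | CCCCCCCCCCc1cncc(C(=O)N(C)OC)c1
F3 | step 1 | B-decyl-9-borabicyclo[3.3.1]nonane | CCCCCCCCCCB1C2CCCC1CCC2
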